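(The runs are simulated with made-up constants, and the scatter is random.)

The pitfall with curves that flatten is to take the last reading for a yield and scale it with the charge, when you first need to know how long a flask keeps working.

| flask | starting material | coupling partner | catalyst | time |
|---|---|---|---|---|
| beta | 0.0500 M | 0.125 M | 0.00400 M |  |
| eta | 0.0250 M | 0.100 M | 0.00400 M |  |
| theta | 0.100 M | 0.125 M | 0.00400 M |  |
| delta | 0.150 M | 0.380 M | 0.00400 M | 110 min |

- beta run (time / min: [target] / M): 4.9: 0.0012; 15: 0.0035; 28: 0.0085; 45: 0.0119; 64: 0.0127; 86: 0.0160; 110: 0.0162
- eta run (time / min: [target] / M): 4.9: 8 × 10⁻⁴; 15: 0.0038; 28: 0.0047; 45: 0.0067; 64: 0.0091; 86: 0.0107; 110: 0.0098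
- theta run (time / min: [target] / M): 4.9: 7 × 10⁻⁴; 15: 0.0051; 28: 0.0123; 45: 0.0157; 64: 0.0197; 86: 0.0231; 110: 0.0248

(scatter of a reading: 8 × 10⁻⁴ M)

* reaction order in [coupling partner] at the outset, round the charge of the beta run, defined at two percent of the starting material turned into target
* reaction order in [starting material] at the outset, round the charge of the beta run, defined at two percent of the starting material turned into target (one fixed amount of target, the same in the runs compared)
* target in the delta run at 110 min, as a share of the starting material charged

- Overall: starting material + coupling partner -> target, with catalyst as catalyst.
- Constant volume, constant temperature.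
- Readings of a species count what is bound in complexes too.
- An order is taken over about fifteen percent of the charge, up and down.

Take as early pace u, in each run, the target at 28 min divided by that time, and divide the target at 110 min by u. The beta run gives 53.4 min, the eta run 58.4 min and the theta run 56.5 min. Their mean, the working time W = 56.1 min, is how long a flask would have to hold its early pace to make what it made by the last reading. The charge of starting material differs by a factor 4.00 between eta and theta, but the beta reading under u by itself carries a scatter of 9.41 %, so the three values of W are rough readings, and carrying their mean over to the delta run is an assumption.

For the delta run, then, target = W u, and you need a bracket on u. Theta over beta gives, for the target at 110 min, an exponent in starting material of 0.614; this comes from a ratio of last readings, it is not the order at the outset that is asked, and using it for the pace is a further assumption. From below, I assume extra coupling partner does not slow the flask: theta's pace, scaled to delta's starting material with that exponent, gives 0.0316 M, or 21.1 % of the charge. From above, I assume the pace grows no faster than in proportion to coupling partner, which gives 64.0 %. To tighten this, beta over eta at the last reading, with starting material taken out, leaves an exponent in coupling partner of 0.344, from one pair of readings, and my own figure of 30.9 %.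

The forecast gives 0.35, 0.5 and 29 %, inside the bracket, with the words “This points to catalyst dying or product inhibition, not reactant exhaustion”.

The flask gives 0.35, 0.30 and 23.5 %, which is inside the bracket and lower than the forecast.

    catalyst + starting material → catalyst-substrate complex (6.300 M⁻¹ min⁻¹)
    catalyst-substrate complex + coupling partner → target + catalyst (2.886 M⁻¹ min⁻¹)
    starting material → decomposed substrate (0.02448 min⁻¹)
    catalyst + starting material ⇌ idle catalyst-substrate complex, settled at all times (31.90 M⁻¹)

In the delta run, decomposition of starting material ran from the first minute with a lifetime of 40.8 min, beside the catalyst cycle, while at the start the idle catalyst-substrate complex held 4.78 times the free catalyst. By 110 min that decomposition by itself brings the fraction left to 6.77 %. Delta's 0.0353 M of target asks, at W, a mean early pace of 6.30 × 10⁻⁴ M min⁻¹. In the theta run, the simulated rate 3.6 × 10⁻⁴ M min⁻¹ times W gives 0.0204 M, against the last reading of 0.0248 M.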